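# Proposed total synthesis of 4,5′-dimethoxy-2′,7-dimethyl-[1,1′-binaphthalene]-2,4′,5,6′-tetrol (CNP0147277.0) by aryne acyl-alkylation

Locants used throughout: unit A (3,8-dihydroxy-1-methoxy-6-methylnaphthalene, joined through C4) has carbons C1 to C8a, with ring P = C1, C2, C3, C4, C4a, C8a and ring Q its benzo ring. Unit B (4,6-dihydroxy-5-methoxy-2-methylnaphthalene, joined through C1′) has primed carbons, with ring R = C1′ to C4′, C4a′, C8a′ and ring S its benzo ring.

## The problem

The target is an unsymmetrical 1,1′-binaphthyl in which C4 of unit A is bonded to C1′ of unit B. That bond is flanked by the C3 hydroxyl and the peri C5–H on one side and by the C2′ methyl and the peri C8′–H on the other. It is therefore as crowded as the axis of a 2,2′-disubstituted 1,1′-binaphthyl, and a direct aryl–aryl coupling would need both electron-rich partners functionalised at their most hindered carbons. There is no stereocentre. The axis is the only stereo element and is not specified, so every control problem is regiochemical: of six oxygens, O1 and O5′ must be methyl ethers while their peri neighbours O8 and O4′ and the remaining O3 and O6′ stay free. The free tetrol contains a naphthalene-1,3-diol fused to a peri-oxygenated ring and is prone to autoxidation at C2 and C4, so the hydroxyls should stay masked until a last neutral step, and late Lewis acids that could scramble the methyl ethers are excluded. The enabling feature lies in ring P. The fusion carbons C8a and C4a are ortho and meta to the C8 oxygen; C8a carries the oxygenated C1 with C2 behind it, and C4a carries C4, which holds unit B and is followed by the oxygenated C3. Read as an acetyl group on C8a and an aryl-substituted acetate on C4a, this is the pair of neighbouring substituents a β-ketoester delivers to the two carbons of an aryne, with the acyl group ending beside the alkoxy substituent. Ring R shows the same pattern (C4′ on C4a′ next to the C5′ methoxy group, C1′ on C8a′), so an aryne insertion with a 1,3-diketone can build unit B as well.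

## Retrosynthesis

**34 from 33.** The last cut removes four O–benzyl bonds (O3, O8, O4′, O6′). Benzyl is preferred to acetal or silyl masks because one hydrogenolysis frees all four phenols without acid, base or fluoride, and because benzyl ethers survive fluoride-generated arynes, alkoxides and hydride bases. The forward step only has to leave the two methyl ethers and the arene rings alone.

**33 from 31 through 32.** The O1–methyl and O3–benzyl bonds are cut next. In diol 31 the O1 hydroxyl is hydrogen-bonded to the peri benzyloxy oxygen at C8 and is the weaker acid, while the O3 hydroxyl is an ordinary β-naphthol hydroxyl. Benzylating O3 first (32) and then forcing the methylation of O1 (33) uses that difference. The reverse order is not available, because nothing makes O1 the more reactive site. The forward steps need mono-alkylation at oxygen without C-alkylation of the electron-rich diol.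

**31 from 30.** Ring P is opened at C2–C3, the bond of a Dieckmann-type condensation between the methyl of an aryl methyl ketone and an ester carbonyl. Cutting here, and not at C1–C2 or C3–C4, leaves both halves of ring P as carbonyl groups: an acetyl on C8a and an acetic ester on C4a. It also turns C4 into an sp3 methine, so the crowded axis becomes an ordinary single bond to a benzylic carbon. The forward reaction must run under equilibrating alkoxide, because the methine is the more acidic site, and without oxygen.

**30 from 20 and 28.** C4–C4a and C1–C8a are cut together. Ketoester 20 supplies C1 to C4 with unit B already attached, and silyl triflate 28 supplies ring Q as aryne 29. The neighbouring cut at the axis would be a cross-coupling of two naphthalenes. This cut never makes C4–C1′: that bond is present in 20 as the link between the α-carbon and unit B, and the difficult bond formation is moved to C4–C4a, where the electrophile is an aryne. The precursors are a trisubstituted benzene and a naphthylacetoacetate. The forward reaction must add the enolate carbon to the aryne carbon meta to the benzyloxy group and transfer the acetyl group, not the ester.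

**20 from 19; 19 from 16 and 17; 16 from 15; 15 from 14.** The acetyl group is cut from the α-carbon (enolate C-acylation of ester 19). The C1′–CH2 bond is cut next: bromide 16 is coupled with the zinc enolate 18 made from methyl bromoacetate 17. Then come the C1′–Br bond (bromination of 15 para to the C4′ benzyloxy group) and the O4′ benzyl group (from naphthol 14). Attaching the side chain after ring R exists costs two steps more than building it in during the ring synthesis (the fallback to step 8). In return each step is of a routine kind, and its regiochemistry is fixed by groups already present.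

**14 from 10 and 11.** Ring R is cut at C1′–C8a′, C4′–C4a′ and C2′–C3′. Aryne 12 from silyl triflate 10 takes up acetylacetone 11 across its triple bond to give diketone 13, which closes by aldol condensation. This mirrors the key step and places the C4′ hydroxyl beside the C5′ methoxy group through the same alkoxy-directed insertion. A Stobbe or Friedel–Crafts annulation from vanillin would instead have to close at the crowded carbon between the formyl and methoxy groups. The precursor is again a trisubstituted benzene.

**10 from 1; 28 from 21.** Both silyl triflates are cut at C–Si and O–S and traced through carbamates (5 and 8; 23 and 26) to phenols 4 and 22. The carbamate and the neighbouring ether direct lithiation to the carbon between them, which is where silicon must sit for an aryne steered by a 3-alkoxy group. Phenol 4 comes from vanillin 1 by benzylation (2) and Dakin-type oxidation; phenol 22 comes from orcinol 21 by monobenzylation.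

## Roads not taken

**Alternative 1: one-carbon ring expansion of an indanone.** Ring R would be finished last by inserting C3′ between C2′ and C4′. Indanone A2 would come from a Nazarov cyclisation and already carries the complete, protected unit A on its C3. Its silyl enol ether takes up dibromocarbene, and the dibromocyclopropane opens with loss of bromide and silicon to the bromonaphthol A1, whose bromine would fall in the final hydrogenolysis.

- Merit: the bond between the two units is made by carbonyl chemistry at an sp2 carbon long before it becomes a biaryl axis. This is easier than sending a crowded enolate into an aryne, and the ring expansion of indanone silyl enol ethers to 2-halo-1-naphthols is a known reaction type.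
- Weak points: unit A must first be made complete and functionalised at C4, so ring P and its O1/O3 differentiation are postponed, not solved, and the plan runs through two separate naphthalene syntheses. The Nazarov step works on a very electron-rich system that can also cyclise into unit A. Dibromocarbene is an electrophile towards alkoxynaphthalenes and must select the enol ether among them.
- Comparison: against the easier inter-unit bond, the chosen plan sets convergence. One operation joins the halves and lays down both ring P bonds, and both naphthalenes come from the same kind of aryne chemistry.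

**Alternative 2: pyranone-to-resorcinol ring transformation.** The cut is C4–C4a, made by a biomimetic aldol condensation. Hydroxide opens the 4-pyranone ring of A4, a cyclohexanedione-fused pyranone with the unit B methylene group on its C2. The resulting enolised polyketone condenses through its benzylic carbon C4 with the ring carbonyl at C4a and gives resorcinol A3, in which ring Q is still a cyclohexanone.

- Where it is better: in A3 the O1 hydroxyl is chelated to the peri ketone at C8, the textbook situation for leaving it untouched while O3 is benzylated. The chosen plan relies on the weaker hydrogen bond to an ether oxygen. The crowded C4–C4a bond is also formed intramolecularly.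
- Weak points: ring Q must be dehydrogenated to the C8 naphthol late, in the presence of four benzyl ethers and two electron-rich rings. The open polyketone has other condensation modes, such as reclosure to the pyranone or closure through C2. The side chain needs the same unit B acetic ester 19 anyway.
- Comparison: against the better hydroxyl differentiation, the chosen plan sets a ring Q that is aromatic from the start and a shorter sequence after the key step.

**Alternative 3: benzocyclobutenone plus siloxyalkyne.** Ring P is cut at C1–C2 and C3–C4. Benzocyclobutenone A6, which carries unit B on its sp3 carbon (the future C4), opens thermally to an o-quinoid vinylketene, and siloxyalkyne A7 adds across C1 and C4 to give naphthol A5.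

- Where it is better: A5 emerges with O1 as a free hydroxyl and O3 as a silyl ether, so the mechanism distinguishes the two oxygens and O1 can be methylated without a selectivity question. This is exactly the weak point of the chosen plan.
- Weak points: A6 is not a simple compound. It needs a four-membered ring on the orcinol-derived benzene, most easily reached from aryne 29 by a [2+2] cycloaddition, and then the hindered bond to unit B at the α-carbon of a strained ketone, so the union of the two units is still unsolved. The electrocyclic opening interrupts the aromaticity of ring Q and needs high temperature, at which a vinylketene with a bulky C4 substituent can dimerise or be lost through a 1,5-hydrogen shift.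
- Comparison: the chosen plan uses the aryne once, directly for both bonds of ring P, and pays for this with one selective alkylation.

Key step: step 15

Remark on the chemistry: the structure fixes no sense of twist at the C4–C1′ axis and has no stereocentre, so the racemic biaryl is taken as the goal.

## Route

Step 1
Reactants: 1 vanillin (4-hydroxy-3-methoxybenzaldehyde)
Product: 2 4-(benzyloxy)-3-methoxybenzaldehyde
Conditions: BnBr, K2CO3, DMF, rt
Reagents that add atoms: benzyl bromide, BrCc1ccccc1
Why: Williamson ether synthesis at the only acidic site; the aldehyde is inert to K2CO3 and benzyl bromide.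

Step 2
Reactants: 2 4-(benzyloxy)-3-methoxybenzaldehyde
Product: 4 4-(benzyloxy)-3-methoxyphenol, via aryl formate 3 (not isolated)
Conditions: mCPBA, CH2Cl2, rt; then K2CO3 (cat.), MeOH, rt
Reagents that add atoms: mCPBA (3-chloroperoxybenzoic acid), OOC(=O)c1cccc(Cl)c1
Why: Baeyer–Villiger (Dakin-type) oxidation of an electron-rich benzaldehyde: the 4-alkoxyaryl group migrates in preference to hydride and gives formate 3, which mild methanolysis converts into the phenol; the benzyl ether is untouched.

Step 3
Reactants: 4 4-(benzyloxy)-3-methoxyphenol
Product: 5 4-(benzyloxy)-3-methoxyphenyl N-isopropylcarbamate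
Conditions: i-PrNCO, Et3N (cat.), CH2Cl2, rt
Reagents that add atoms: isopropyl isocyanate, CC(C)N=C=O
Why: Base-catalysed addition of the phenol to the isocyanate gives an N-monosubstituted carbamate, a strong directing group for metalation that can later be removed by base-induced elimination.

Step 4
Reactants: 5 4-(benzyloxy)-3-methoxyphenyl N-isopropylcarbamate
Product: 8 4-(benzyloxy)-3-methoxy-2-(trimethylsilyl)phenyl N-isopropylcarbamate, via N-silyl carbamate 6 (not isolated), via N-silyl C-silyl carbamate 7 (not isolated)
Conditions: TBSOTf, TMEDA, Et2O, 0 °C to rt; n-BuLi, TMEDA, −78 °C; TMSCl, −78 °C to rt; aq NaHSO4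
Reagents that add atoms: chlorotrimethylsilane, C[Si](C)(C)Cl
Why: Directed ortho-metalation: after in-flask N-silylation (6), the carbamate and the methoxy group together direct n-BuLi to the carbon between them, and the aryllithium is quenched by TMSCl (7). Aqueous acid removes only the N-silyl group; the benzyloxy group is not adjacent to the lithiated carbon and is not deprotonated at −78 °C.

Step 5
Reactants: 8 4-(benzyloxy)-3-methoxy-2-(trimethylsilyl)phenyl N-isopropylcarbamate
Product: 10 4-(benzyloxy)-3-methoxy-2-(trimethylsilyl)phenyl trifluoromethanesulfonate, via silyl phenol 9 (not isolated)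
Conditions: DBU, Et2NH, MeCN, 40 °C; then PhNTf2, rt
Reagents that add atoms: N-phenylbis(trifluoromethanesulfonimide), O=S(=O)(N(c1ccccc1)S(=O)(=O)C(F)(F)F)C(F)(F)F
Why: DBU eliminates isopropyl isocyanate from the N–H carbamate (E1cB), diethylamine traps it as a urea, and the phenoxide of 9 is triflated in the same flask. No fluoride or acid is present, so the aryl–silicon bond survives.

Step 6
Reactants: 10 4-(benzyloxy)-3-methoxy-2-(trimethylsilyl)phenyl trifluoromethanesulfonate; 11 acetylacetone (pentane-2,4-dione, 3 equiv)
Product: 14 7-(benzyloxy)-8-methoxy-3-methylnaphthalen-1-ol, via aryne 12 (not isolated), via diketone 13 (not isolated)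
Conditions: CsF, MeCN, 80 °C; then K2CO3, MeOH, 50 °C
Reagents that add atoms: none
Why: Fluoride-induced 1,2-elimination gives aryne 12; the acetylacetone enolate adds through carbon to the aryne carbon meta to the methoxy group, and the aryl anion beside the methoxy group takes over one acetyl group through a four-membered alkoxide (aryne acyl-alkylation of a 1,3-diketone). Diketone 13 then closes by intramolecular aldol condensation of the aryl methyl ketone onto the aliphatic ketone, the usual mode for 2-acylbenzyl ketones, and dehydrates and enolises to the 1-naphthol. The other aldol mode would attack an aryl ketone flanked on both sides and would place a methyl group peri to the methoxy group.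

Step 7
Reactants: 14 7-(benzyloxy)-8-methoxy-3-methylnaphthalen-1-ol
Product: 15 1,7-bis(benzyloxy)-8-methoxy-3-methylnaphthalene
Conditions: BnBr, K2CO3, DMF, 60 °C
Reagents that add atoms: benzyl bromide, BrCc1ccccc1
Why: Williamson ether synthesis; the hydroxyl is hydrogen-bonded to the peri methoxy group, hence DMF and heat, and no other acidic site is present.

Step 8
Reactants: 15 1,7-bis(benzyloxy)-8-methoxy-3-methylnaphthalene
Product: 16 4,6-bis(benzyloxy)-1-bromo-5-methoxy-2-methylnaphthalene
Conditions: NBS, MeCN, 0 °C, dark
Reagents that add atoms: N-bromosuccinimide, O=C1CCC(=O)N1Br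
Why: Electrophilic aromatic bromination; in the numbering of 15, C4 is an α-position para to the C1 benzyloxy group and ortho to the methyl group. The C8 methoxy group is twisted out of conjugation by its two neighbours and activates C5 less.

Step 9
Reactants: 16 4,6-bis(benzyloxy)-1-bromo-5-methoxy-2-methylnaphthalene; 17 methyl bromoacetate
Product: 19 methyl 2-[4,6-bis(benzyloxy)-5-methoxy-2-methylnaphthalen-1-yl]acetate, via Reformatsky reagent 18 (not isolated)
Conditions: Zn, THF, rt (17 to 18); then 16, Pd(dba)2 (cat.), P(t-Bu)3 (cat.), THF, 60 °C
Reagents that add atoms: none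
Why: Negishi-type coupling of the Reformatsky reagent 18, a zinc ester enolate, with the aryl bromide under zerovalent palladium and a bulky trialkylphosphine, a combination that tolerates ortho-substituted aryl bromides. The neutral zinc enolate leaves the benzyl ethers and the product ester alone.

Step 10
Reactants: 19 methyl 2-[4,6-bis(benzyloxy)-5-methoxy-2-methylnaphthalen-1-yl]acetate
Product: 20 methyl 2-[4,6-bis(benzyloxy)-5-methoxy-2-methylnaphthalen-1-yl]-3-oxobutanoate (racemic, largely enolised)
Conditions: LiN(SiMe3)2 (2.2 equiv), THF, −78 °C; 1-acetylimidazole, −78 to 0 °C; aq NH4Cl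
Reagents that add atoms: 1-acetylimidazole, CC(=O)n1ccnc1
Why: Crossed Claisen-type C-acylation of the lithium ester enolate; the acylimidazole gives a stable tetrahedral adduct, and the second equivalent of base deprotonates the more acidic product, so the reaction stops at the β-ketoester.

Step 11
Reactants: 21 orcinol (5-methylbenzene-1,3-diol, in excess)
Product: 22 3-(benzyloxy)-5-methylphenol
Conditions: BnBr (0.5 equiv), K2CO3, acetone, reflux
Reagents that add atoms: benzyl bromide, BrCc1ccccc1
Why: Statistical Williamson mono-alkylation of a symmetrical diphenol; the excess of orcinol suppresses the dibenzyl ether and is separable by its solubility in aqueous base.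

Step 12
Reactants: 22 3-(benzyloxy)-5-methylphenol
Product: 23 3-(benzyloxy)-5-methylphenyl N-isopropylcarbamate
Conditions: i-PrNCO, Et3N (cat.), CH2Cl2, rt
Reagents that add atoms: isopropyl isocyanate, CC(C)N=C=O
Why: Base-catalysed carbamoylation of the phenol, as in step 3.

Step 13
Reactants: 23 3-(benzyloxy)-5-methylphenyl N-isopropylcarbamate
Product: 26 3-(benzyloxy)-5-methyl-2-(trimethylsilyl)phenyl N-isopropylcarbamate, via N-silyl carbamate 24 (not isolated), via N-silyl C-silyl carbamate 25 (not isolated)
Conditions: TBSOTf, TMEDA, Et2O, 0 °C to rt; n-BuLi, TMEDA, −78 °C; TMSCl, −78 °C to rt; aq NaHSO4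
Reagents that add atoms: chlorotrimethylsilane, C[Si](C)(C)Cl
Why: Directed ortho-metalation as in step 4; the carbamate and the benzyloxy group flank the same carbon and direct lithiation there. The aryllithium is silylated at −78 °C before proton transfer from the benzylic CH2 or metalation of the ring methyl group can compete.

Step 14
Reactants: 26 3-(benzyloxy)-5-methyl-2-(trimethylsilyl)phenyl N-isopropylcarbamate
Product: 28 3-(benzyloxy)-5-methyl-2-(trimethylsilyl)phenyl trifluoromethanesulfonate, via silyl phenol 27 (not isolated)
Conditions: DBU, Et2NH, MeCN, 40 °C; then PhNTf2, rt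
Reagents that add atoms: N-phenylbis(trifluoromethanesulfonimide), O=S(=O)(N(c1ccccc1)S(=O)(=O)C(F)(F)F)C(F)(F)F
Why: Carbamate cleavage by E1cB elimination and triflation of the phenoxide in one flask, as in step 5.

Step 15
Reactants: 20 methyl 2-[4,6-bis(benzyloxy)-5-methoxy-2-methylnaphthalen-1-yl]-3-oxobutanoate; 28 3-(benzyloxy)-5-methyl-2-(trimethylsilyl)phenyl trifluoromethanesulfonate
Product: 30 methyl 2-[2-acetyl-3-(benzyloxy)-5-methylphenyl]-2-[4,6-bis(benzyloxy)-5-methoxy-2-methylnaphthalen-1-yl]acetate (racemic), via aryne 29 (not isolated)
Conditions: CsF, MeCN, 80 °C, slow addition of 28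
Reagents that add atoms: none
Why: Fluoride removes the silyl group of 28 and triflate leaves, giving aryne 29; the caesium enolate of 20 adds through carbon to the aryne carbon meta to the benzyloxy group (the future C4a), which puts the aryl anion on the carbon next to oxygen (C8a), where the inductive effect of the ether stabilises it and towards which a 3-alkoxy aryne is distorted. This anion adds to the neighbouring ketone carbonyl in a 4-exo-trig closure to a benzocyclobutenoxide, which fragments by cleaving the former bond between the α-carbon and the acetyl group, so that acetyl ends on C8a and the ester-stabilised benzylic carbanion at C4 is protonated. The closest known reaction is the acyl-alkylation of arynes from ortho-silylaryl triflates with β-ketoesters, including α-substituted ones; the α-(2-methylnaphthyl) group makes this a hindered member of the class. No ring remains in the product: the four-membered ring is transient, and C4–C4a and C1–C8a are the two skeletal bonds gained. One stereocentre, the methine carbon, arises from an uncontrolled protonation and is racemic; it disappears when ring P becomes aromatic in step 16. Three selectivities are needed: the sense of addition to the aryne, secured by the C8 benzyloxy group; ketone over ester in the acyl transfer, secured by the higher electrophilicity of the acetyl carbonyl; and C- over O-arylation, favoured by the soft carbon terminus and by slow addition of 28, which keeps the aryne concentration low.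

Step 16
Reactants: 30 methyl 2-[2-acetyl-3-(benzyloxy)-5-methylphenyl]-2-[4,6-bis(benzyloxy)-5-methoxy-2-methylnaphthalen-1-yl]acetate
Product: 31 8-(benzyloxy)-4-[4,6-bis(benzyloxy)-5-methoxy-2-methylnaphthalen-1-yl]-6-methylnaphthalene-1,3-diol (racemic axis)
Conditions: NaOMe, MeOH/THF (degassed), 60 °C, argon; AcOH
Reagents that add atoms: none
Why: Dieckmann-type (intramolecular Claisen) condensation: under equilibrating methoxide the methyl ketone enolate attacks the ester carbonyl in a 6-exo-trig closure forming C2–C3, methanol is lost and the 1,3-diketone tautomerises to the aromatic naphthalene-1,3-diol, which removes the stereocentre and creates the biaryl axis. Oxygen is excluded because the anion of the 4-aryl-1,3-diol autoxidises at C4.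

Step 17
Reactants: 31 8-(benzyloxy)-4-[4,6-bis(benzyloxy)-5-methoxy-2-methylnaphthalen-1-yl]-6-methylnaphthalene-1,3-diol
Product: 32 3,8-bis(benzyloxy)-4-[4,6-bis(benzyloxy)-5-methoxy-2-methylnaphthalen-1-yl]-6-methylnaphthalen-1-ol
Conditions: BnBr (1.0 equiv), K2CO3, acetone, rt, argon
Reagents that add atoms: benzyl bromide, BrCc1ccccc1
Why: Williamson ether synthesis under kinetic control: the C1 hydroxyl is hydrogen-bonded to the peri benzyloxy oxygen and is the weaker acid, so a weak base and one equivalent of benzyl bromide should alkylate the C3 phenoxide; K2CO3 in acetone favours O- over C-alkylation.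

Step 18
Reactants: 32 3,8-bis(benzyloxy)-4-[4,6-bis(benzyloxy)-5-methoxy-2-methylnaphthalen-1-yl]-6-methylnaphthalen-1-ol
Product: 33 3,8-bis(benzyloxy)-4-[4,6-bis(benzyloxy)-5-methoxy-2-methylnaphthalen-1-yl]-1-methoxy-6-methylnaphthalene
Conditions: NaH, MeI, DMF, 0 °C to rt
Reagents that add atoms: iodomethane, CI
Why: Williamson methylation; with O3 capped, the remaining hydrogen-bonded peri hydroxyl is deprotonated irreversibly by NaH and methylated, and no other acidic or electrophilic site remains.

Step 19
Reactants: 33 3,8-bis(benzyloxy)-4-[4,6-bis(benzyloxy)-5-methoxy-2-methylnaphthalen-1-yl]-1-methoxy-6-methylnaphthalene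
Product: 34 4,5′-dimethoxy-2′,7-dimethyl-[1,1′-binaphthalene]-2,4′,5,6′-tetrol (racemic; the target)
Conditions: H2 (1 atm), Pd/C (10% Pd on carbon), EtOAc/MeOH, rt
Reagents that add atoms: none
Why: Catalytic hydrogenolysis of four aryl benzyl ethers under neutral conditions; the methyl ethers, the arene rings and the biaryl bond are untouched, and the air-sensitive tetrol is set free only at the end.

## Compound list

1 | vanillin (4-hydroxy-3-methoxybenzaldehyde) | COc1cc(C=O)ccc1O | starting material
2 | 4-(benzyloxy)-3-methoxybenzaldehyde | COc1cc(C=O)ccc1OCc1ccccc1 | intermediate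
3 | 4-(benzyloxy)-3-methoxyphenyl formate | COc1cc(OC=O)ccc1OCc1ccccc1 | intermediate (not isolated)
4 | 4-(benzyloxy)-3-methoxyphenol | COc1cc(O)ccc1OCc1ccccc1 | intermediate
5 | 4-(benzyloxy)-3-methoxyphenyl N-isopropylcarbamate | COc1cc(OC(=O)NC(C)C)ccc1OCc1ccccc1 | intermediate
6 | 4-(benzyloxy)-3-methoxyphenyl N-(tert-butyldimethylsilyl)-N-isopropylcarbamate | COc1cc(OC(=O)N(C(C)C)[Si](C)(C)C(C)(C)C)ccc1OCc1ccccc1 | intermediate (not isolated)
7 | 4-(benzyloxy)-3-methoxy-2-(trimethylsilyl)phenyl N-(tert-butyldimethylsilyl)-N-isopropylcarbamate | COc1c(OCc2ccccc2)ccc(OC(=O)N(C(C)C)[Si](C)(C)C(C)(C)C)c1[Si](C)(C)C | intermediate (not isolated)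
8 | 4-(benzyloxy)-3-methoxy-2-(trimethylsilyl)phenyl N-isopropylcarbamate | COc1c(OCc2ccccc2)ccc(OC(=O)NC(C)C)c1[Si](C)(C)C | intermediate
9 | 4-(benzyloxy)-3-methoxy-2-(trimethylsilyl)phenol | COc1c(OCc2ccccc2)ccc(O)c1[Si](C)(C)C | intermediate (not isolated)
10 | 4-(benzyloxy)-3-methoxy-2-(trimethylsilyl)phenyl trifluoromethanesulfonate | COc1c(OCc2ccccc2)ccc(OS(=O)(=O)C(F)(F)F)c1[Si](C)(C)C | intermediate
11 | acetylacetone (pentane-2,4-dione) | CC(=O)CC(C)=O | starting material
12 | 4-(benzyloxy)-3-methoxybenzyne (1-(benzyloxy)-2-methoxy-3,4-didehydrobenzene) | COC1=C(OCc2ccccc2)C=CC#C1 | intermediate (not isolated)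
13 | 1-[2-acetyl-4-(benzyloxy)-3-methoxyphenyl]propan-2-one | CC(=O)Cc1ccc(OCc2ccccc2)c(OC)c1C(C)=O | intermediate (not isolated)
14 | 7-(benzyloxy)-8-methoxy-3-methylnaphthalen-1-ol | COc1c(OCc2ccccc2)ccc2cc(C)cc(O)c12 | intermediate
15 | 1,7-bis(benzyloxy)-8-methoxy-3-methylnaphthalene | COc1c(OCc2ccccc2)ccc2cc(C)cc(OCc3ccccc3)c12 | intermediate
16 | 4,6-bis(benzyloxy)-1-bromo-5-methoxy-2-methylnaphthalene | COc1c(OCc2ccccc2)ccc2c(Br)c(C)cc(OCc3ccccc3)c12 | intermediate
17 | methyl bromoacetate | COC(=O)CBr | starting material
18 | bromo(2-methoxy-2-oxoethyl)zinc | COC(=O)C[Zn]Br | intermediate (not isolated)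
19 | methyl 2-[4,6-bis(benzyloxy)-5-methoxy-2-methylnaphthalen-1-yl]acetate | COC(=O)Cc1c(C)cc(OCc2ccccc2)c2c(OC)c(OCc3ccccc3)ccc12 | intermediate
20 | methyl 2-[4,6-bis(benzyloxy)-5-methoxy-2-methylnaphthalen-1-yl]-3-oxobutanoate (racemic) | COC(=O)C(C(C)=O)c1c(C)cc(OCc2ccccc2)c2c(OC)c(OCc3ccccc3)ccc12 | intermediate
21 | orcinol (5-methylbenzene-1,3-diol) | Cc1cc(O)cc(O)c1 | starting material
22 | 3-(benzyloxy)-5-methylphenol | Cc1cc(O)cc(OCc2ccccc2)c1 | intermediate
23 | 3-(benzyloxy)-5-methylphenyl N-isopropylcarbamate | Cc1cc(OCc2ccccc2)cc(OC(=O)NC(C)C)c1 | intermediate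
24 | 3-(benzyloxy)-5-methylphenyl N-(tert-butyldimethylsilyl)-N-isopropylcarbamate | Cc1cc(OCc2ccccc2)cc(OC(=O)N(C(C)C)[Si](C)(C)C(C)(C)C)c1 | intermediate (not isolated)
25 | 3-(benzyloxy)-5-methyl-2-(trimethylsilyl)phenyl N-(tert-butyldimethylsilyl)-N-isopropylcarbamate | Cc1cc(OCc2ccccc2)c([Si](C)(C)C)c(OC(=O)N(C(C)C)[Si](C)(C)C(C)(C)C)c1 | intermediate (not isolated)
26 | 3-(benzyloxy)-5-methyl-2-(trimethylsilyl)phenyl N-isopropylcarbamate | Cc1cc(OCc2ccccc2)c([Si](C)(C)C)c(OC(=O)NC(C)C)c1 | intermediate
27 | 3-(benzyloxy)-5-methyl-2-(trimethylsilyl)phenol | Cc1cc(O)c([Si](C)(C)C)c(OCc2ccccc2)c1 | intermediate (not isolated)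
28 | 3-(benzyloxy)-5-methyl-2-(trimethylsilyl)phenyl trifluoromethanesulfonate | Cc1cc(OCc2ccccc2)c([Si](C)(C)C)c(OS(=O)(=O)C(F)(F)F)c1 | intermediate
29 | 3-(benzyloxy)-5-methylbenzyne (1-(benzyloxy)-5-methyl-2,3-didehydrobenzene) | CC1=CC#CC(OCc2ccccc2)=C1 | intermediate (not isolated)
30 | methyl 2-[2-acetyl-3-(benzyloxy)-5-methylphenyl]-2-[4,6-bis(benzyloxy)-5-methoxy-2-methylnaphthalen-1-yl]acetate (racemic) | COC(=O)C(c1cc(C)cc(OCc2ccccc2)c1C(C)=O)c1c(C)cc(OCc2ccccc2)c2c(OC)c(OCc3ccccc3)ccc12 | intermediate
31 | 8-(benzyloxy)-4-[4,6-bis(benzyloxy)-5-methoxy-2-methylnaphthalen-1-yl]-6-methylnaphthalene-1,3-diol (racemic axis) | Oc1cc(O)c(-c2c(C)cc(OCc3ccccc3)c3c(OC)c(OCc4ccccc4)ccc23)c2cc(C)cc(OCc3ccccc3)c12 | intermediate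
32 | 3,8-bis(benzyloxy)-4-[4,6-bis(benzyloxy)-5-methoxy-2-methylnaphthalen-1-yl]-6-methylnaphthalen-1-ol (racemic axis) | Oc1cc(OCc2ccccc2)c(-c2c(C)cc(OCc3ccccc3)c3c(OC)c(OCc4ccccc4)ccc23)c2cc(C)cc(OCc3ccccc3)c12 | intermediate
33 | 3,8-bis(benzyloxy)-4-[4,6-bis(benzyloxy)-5-methoxy-2-methylnaphthalen-1-yl]-1-methoxy-6-methylnaphthalene (racemic axis) | COc1cc(OCc2ccccc2)c(-c2c(C)cc(OCc3ccccc3)c3c(OC)c(OCc4ccccc4)ccc23)c2cc(C)cc(OCc3ccccc3)c12 | intermediate
34 | 4,5′-dimethoxy-2′,7-dimethyl-[1,1′-binaphthalene]-2,4′,5,6′-tetrol (racemic axis) | COc1cc(O)c(-c2c(C)cc(O)c3c(OC)c(O)ccc23)c2cc(C)cc(O)c12 | target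

## Step count and least certain steps

Total: 19 steps. Longest linear sequence: 15 steps (steps 1 to 10, then 15 to 19). The orcinol branch (steps 11 to 14) joins at step 15.

**Step 15 (key step).** The enolate carbon of 20 is flanked by the C2′ methyl group and the peri C8′–H, so carbon attack on the aryne may be slow. Three processes could then take over: O-arylation of the enol, protonation of the aryl anion before acyl transfer (plain α-arylation), or self-reaction of the aryne.

Fallback, a Suzuki–Miyaura biaryl coupling in place of the insertion of the hindered ketoester; it sets out from silyl triflate 28 and bromide 16 and returns at 33.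
- Aryne 29 is inserted into commercial methyl acetoacetate (CsF, MeCN, 80 °C), the unhindered parent case of the same reaction, to give methyl 2-[2-acetyl-3-(benzyloxy)-5-methylphenyl]acetate F1.
- NaOMe closes ring P to 8-(benzyloxy)-6-methylnaphthalene-1,3-diol F2.
- Benzylation at O3 gives 3,8-bis(benzyloxy)-6-methylnaphthalen-1-ol F3, and methylation gives 3,8-bis(benzyloxy)-1-methoxy-6-methylnaphthalene F4. This uses the same hydrogen-bond argument as step 17, on a compound without the bulky aryl group.
- NBS brominates C4, which is para to the methoxy and ortho to the benzyloxy group, giving 3,8-bis(benzyloxy)-4-bromo-1-methoxy-6-methylnaphthalene F5.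
- Bromide 16 is converted (n-BuLi, B(OiPr)3, then aqueous acid) into [4,6-bis(benzyloxy)-5-methoxy-2-methylnaphthalen-1-yl]boronic acid F6.
- F5 and F6 are joined with Pd(OAc)2, SPhos (2-dicyclohexylphosphino-2′,6′-dimethoxybiphenyl) and K3PO4 in toluene/water to give 33, and the route continues with step 19.

The price is a direct coupling at the crowded axis, which the main route avoids.

**Step 17.** Discrimination between the O3 and O1 hydroxyls may be incomplete, and the ambident diol anion may be alkylated at carbon (C2) or twice. It is also sensitive to air.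

Fallback, acylative instead of alkylative differentiation, from 31 to 34.
- Benzyl chloroformate and pyridine acylate the more acidic, non-hydrogen-bonded O3 hydroxyl. A hard acylating agent reacts at oxygen only. The product is benzyl 5-(benzyloxy)-1-[4,6-bis(benzyloxy)-5-methoxy-2-methylnaphthalen-1-yl]-4-hydroxy-7-methylnaphthalen-2-yl carbonate F12.
- The O1 hydroxyl is methylated without a nucleophilic base (Me3OBF4, 1,8-bis(dimethylamino)naphthalene, CH2Cl2) to give benzyl 5-(benzyloxy)-1-[4,6-bis(benzyloxy)-5-methoxy-2-methylnaphthalen-1-yl]-4-methoxy-7-methylnaphthalen-2-yl carbonate F13.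
- The hydrogenolysis of step 19 removes the carbonate together with the three benzyl ethers and gives 34 directly, in the same number of steps.

**Step 8.** Bromination may be unselective: substitution at C5 (para to the methoxy group) or C6 of 15, or a second bromination, would give isomers that are hard to separate. The hindered coupling of step 9 depends on the same bromide.

Fallback, building the side chain in during the ring synthesis; it sets out from silyl triflate 10, acetylacetone 11 and methyl bromoacetate 17 and returns at 19.
- Alkylation of 11 with 17 (K2CO3, acetone) gives methyl 3-acetyl-4-oxopentanoate F7.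
- Insertion of aryne 12 into F7 and aldol closure, under the conditions of step 6, give methyl 2-[6-(benzyloxy)-4-hydroxy-5-methoxy-2-methylnaphthalen-1-yl]acetate F8, with the acetic ester already at C1′.
- Benzylation (BnBr, Cs2CO3, DMF) gives 19.

This bypasses steps 7 to 9. It is kept as the fallback because the aryl anion could also be captured by the side-chain ester and the substituted diketone is a more hindered nucleophile.

**Step 13.** The aryllithium sits next to the benzyloxy group. Proton transfer from the benzylic CH2, followed by [1,2]-Wittig rearrangement, or lithiation at the benzylic position from the outset, would consume the substrate.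

Fallback, lithiation before the benzyl group is present; it sets out from orcinol 21 and returns at 27.
- Both hydroxyls are carbamoylated (i-PrNCO, Et3N) to give 5-methyl-1,3-phenylene bis(N-isopropylcarbamate) F9.
- Directed ortho-metalation between the two carbamates and quenching with TMSCl, under the conditions of step 13 with doubled TBSOTf, give 5-methyl-2-(trimethylsilyl)-1,3-phenylene bis(N-isopropylcarbamate) F10.
- DBU and Et2NH remove both carbamates to give 5-methyl-2-(trimethylsilyl)benzene-1,3-diol F11.
- Statistical monobenzylation (BnBr, K2CO3, acetone) gives silyl phenol 27, which is triflated with PhNTf2 as in step 14 to give 28.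

## Further compounds

F1 | step 15 | methyl 2-[2-acetyl-3-(benzyloxy)-5-methylphenyl]acetate | COC(=O)Cc1cc(C)cc(OCc2ccccc2)c1C(C)=O
F2 | step 15 | 8-(benzyloxy)-6-methylnaphthalene-1,3-diol | Cc1cc(OCc2ccccc2)c2c(O)cc(O)cc2c1
F3 | step 15 | 3,8-bis(benzyloxy)-6-methylnaphthalen-1-ol | Cc1cc(OCc2ccccc2)c2c(O)cc(OCc3ccccc3)cc2c1
F4 | step 15 | 3,8-bis(benzyloxy)-1-methoxy-6-methylnaphthalene | COc1cc(OCc2ccccc2)cc2cc(C)cc(OCc3ccccc3)c12
F5 | step 15 | 3,8-bis(benzyloxy)-4-bromo-1-methoxy-6-methylnaphthalene | COc1cc(OCc2ccccc2)c(Br)c2cc(C)cc(OCc3ccccc3)c12
F6 | step 15 | [4,6-bis(benzyloxy)-5-methoxy-2-methylnaphthalen-1-yl]boronic acid | COc1c(OCc2ccccc2)ccc2c(B(O)O)c(C)cc(OCc3ccccc3)c12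
F7 | step 8 | methyl 3-acetyl-4-oxopentanoate | COC(=O)CC(C(C)=O)C(C)=O
F8 | step 8 | methyl 2-[6-(benzyloxy)-4-hydroxy-5-methoxy-2-methylnaphthalen-1-yl]acetate | COC(=O)Cc1c(C)cc(O)c2c(OC)c(OCc3ccccc3)ccc12
F9 | step 13 | 5-methyl-1,3-phenylene bis(N-isopropylcarbamate) | Cc1cc(OC(=O)NC(C)C)cc(OC(=O)NC(C)C)c1
F10 | step 13 | 5-methyl-2-(trimethylsilyl)-1,3-phenylene bis(N-isopropylcarbamate) | Cc1cc(OC(=O)NC(C)C)c([Si](C)(C)C)c(OC(=O)NC(C)C)c1
F11 | step 13 | 5-methyl-2-(trimethylsilyl)benzene-1,3-diol | Cc1cc(O)c([Si](C)(C)C)c(O)c1
F12 | step 17 | benzyl 5-(benzyloxy)-1-[4,6-bis(benzyloxy)-5-methoxy-2-methylnaphthalen-1-yl]-4-hydroxy-7-methylnaphthalen-2-yl carbonate (racemic axis) | Oc1cc(OC(=O)OCc2ccccc2)c(-c2c(C)cc(OCc3ccccc3)c3c(OC)c(OCc4ccccc4)ccc23)c2cc(C)cc(OCc3ccccc3)c12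
F13 | step 17 | benzyl 5-(benzyloxy)-1-[4,6-bis(benzyloxy)-5-methoxy-2-methylnaphthalen-1-yl]-4-methoxy-7-methylnaphthalen-2-yl carbonate (racemic axis) | COc1cc(OC(=O)OCc2ccccc2)c(-c2c(C)cc(OCc3ccccc3)c3c(OC)c(OCc4ccccc4)ccc23)c2cc(C)cc(OCc3ccccc3)c12
A1 | alternative 1 | 7-(benzyloxy)-4-[2,5-bis(benzyloxy)-4-methoxy-7-methylnaphthalen-1-yl]-2-bromo-8-methoxy-3-methylnaphthalen-1-ol (racemic axis) | COc1cc(OCc2ccccc2)c(-c2c(C)c(Br)c(O)c3c(OC)c(OCc4ccccc4)ccc23)c2cc(C)cc(OCc3ccccc3)c12
A2 | alternative 1 | 6-(benzyloxy)-3-[2,5-bis(benzyloxy)-4-methoxy-7-methylnaphthalen-1-yl]-7-methoxy-2-methyl-2,3-dihydro-1H-inden-1-one (racemic, relative configuration not defined) | CC1C(=O)c2c(OC)c(OCc3ccccc3)ccc2C1c1c(OCc2ccccc2)cc(OC)c2c(OCc3ccccc3)cc(C)cc12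
A3 | alternative 2 | 5-[4,6-bis(benzyloxy)-5-methoxy-2-methylnaphthalen-1-yl]-6,8-dihydroxy-3-methyl-3,4-dihydronaphthalen-1(2H)-one (racemic) | O=C1CC(C)Cc2c1c(O)cc(O)c2-c1c(C)cc(OCc2ccccc2)c2c(OC)c(OCc3ccccc3)ccc12
A4 | alternative 2 | 2-{[4,6-bis(benzyloxy)-5-methoxy-2-methylnaphthalen-1-yl]methyl}-7-methyl-7,8-dihydro-4H-chromene-4,5(6H)-dione (racemic) | O=C1CC(C)CC2=C1C(=O)C=C(Cc1c(C)cc(OCc3ccccc3)c3c(OC)c(OCc4ccccc4)ccc13)O2
A5 | alternative 3 | 8-(benzyloxy)-4-[4,6-bis(benzyloxy)-5-methoxy-2-methylnaphthalen-1-yl]-6-methyl-3-[(triisopropylsilyl)oxy]naphthalen-1-ol (racemic axis) | Oc1cc(O[Si](C(C)C)(C(C)C)C(C)C)c(-c2c(C)cc(OCc3ccccc3)c3c(OC)c(OCc4ccccc4)ccc23)c2cc(C)cc(OCc3ccccc3)c12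
A6 | alternative 3 | 5-(benzyloxy)-8-[4,6-bis(benzyloxy)-5-methoxy-2-methylnaphthalen-1-yl]-3-methylbicyclo[4.2.0]octa-1,3,5-trien-7-one (racemic) | O=C1C(c2c(C)cc(OCc3ccccc3)c3c(OC)c(OCc4ccccc4)ccc23)c2cc(C)cc(OCc3ccccc3)c12
A7 | alternative 3 | (ethynyloxy)triisopropylsilane | C#CO[Si](C(C)C)(C(C)C)C(C)C
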